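A direct plan would esterify 2,3-dihydroxybenzoic acid A1 with octadecan-1-ol A2, either directly under acid catalysis or, after conversion of A1 into 2,3-bis(benzyloxy)benzoic acid A3, by carbodiimide coupling of A3 with A2 to octadecyl 2,3-bis(benzyloxy)benzoate A4, followed by hydrogenolysis of A4. Its weakest steps would be:
- the direct esterification of A1: the waxy, non-volatile alcohol A2 could not be used in excess without a hard separation, and the hydrogen-bonded acid would react slowly while the free catechol self-acylates and oxidises;
- the masking of the catechol on the way to A3 (perbenzylation, then saponification of the benzyl ester): two operations that add no skeletal complexity;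
- the carbodiimide coupling of the ortho-alkoxy acid A3 to the ester A4: slow acyl transfer to the long-chain alcohol A2 would favour N-acylurea formation.

**Strategy.** The route would build the benzene ring instead of decorating one. Ring carbons C1 (ester), C2 (OH) and C3 (OH) of the target are chain carbons C2, C3 and C4 of a 4-(benzyloxy)acetoacetate that already carries the octadecyl ester. Ring carbons C4–C6 come from the symmetrical malonaldehyde equivalent 1,1,3,3-tetramethoxypropane. A formal [3+3] cyclocondensation of the derived 1,3-bis(silyloxy)diene with this bis-acetal would form the C3–C4 and C1–C6 ring bonds and aromatise in one operation. The 1,2,3-pattern is then fixed by connectivity, the ester is made on an aliphatic β-keto ester, and neither an esterification of a catechol acid nor a masking sequence on an arene is needed.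

Key step: step 4

Remark: the target has no stereocentre. Enol ethers 4, 5, 6 and 8 would be used as mixtures of double-bond isomers and the transient 8 and 9 as mixtures of diastereomers. All converge on aromatisation, so their SMILES carry no stereodescriptors.

Step 1
Reactants: 1 ethyl 4-(benzyloxy)-3-oxobutanoate; 2 octadecan-1-ol
Product: 3 octadecyl 4-(benzyloxy)-3-oxobutanoate
Conditions: 1 (1.2 equiv.), 2 (1.0 equiv.), DMAP (0.3 equiv.), 4 Å molecular sieves, toluene, reflux
Reagents that add atoms: none
Why: DMAP-catalysed transesterification of an enolisable β-keto ester should exchange ethanol for the primary C18 alcohol, with the sieves removing ethanol and the waxy alcohol as limiting component so that none remains.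

Step 2
Reactants: 3 octadecyl 4-(benzyloxy)-3-oxobutanoate
Product: 4 octadecyl 4-(benzyloxy)-3-(trimethylsilyloxy)but-2-enoate
Conditions: Me3SiCl (1.5 equiv.), NEt3 (1.6 equiv.), toluene, 20 °C; filtration under argon, concentration
Reagents that add atoms: chlorotrimethylsilane, C[Si](C)(C)Cl
Why: O-silylation of the enolised β-keto ester (silyl enol ether formation) should give the conjugated 3-silyloxy enoate, the benzyl ether and the alkyl ester being inert.

Step 3
Reactants: 4 octadecyl 4-(benzyloxy)-3-(trimethylsilyloxy)but-2-enoate
Product: 6 4-(benzyloxy)-1-(octadecyloxy)-1,3-bis(trimethylsilyloxy)buta-1,3-diene, via lithium dienolate 5 (not isolated)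
Conditions: LiN(iPr)2 (1.5 equiv., commercial solution), THF, −78 °C (−40 °C if the C18 ester separates); Me3SiCl (1.5 equiv.), −78 → 20 °C; hexane, filtration under argon; used crude
Reagents that add atoms: chlorotrimethylsilane, C[Si](C)(C)Cl (the second Me3Si group); lithium diisopropylamide, CC(C)N([Li])C(C)C (the Li of 5, lost again)
Why: Kinetic γ-deprotonation of the vinylogous ester by the hindered amide gives dienolate 5, which is silylated on the ester oxygen (silyl ketene acetal formation) to the Chan-type 1,3-bis(silyloxy)diene, the base being too hindered to add to the carbonyl.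

Step 4
Reactants: 6 4-(benzyloxy)-1-(octadecyloxy)-1,3-bis(trimethylsilyloxy)buta-1,3-diene; 7 1,1,3,3-tetramethoxypropane
Product: 10 octadecyl 3-(benzyloxy)-2-hydroxybenzoate, via open-chain trimethoxy silyl enol ether 8 (not isolated), via dimethoxycyclohexanone 9 (not isolated)
Conditions: Me3SiOTf (0.1–0.3 equiv.), CH2Cl2 (dilute), −78 → 20 °C; then 10% aq. HCl
Reagents that add atoms: none
Why: Me3SiOTf ionises one acetal of 7 to a methoxycarbenium ion, which is attacked by the terminal carbon C4 of diene 6 (vinylogous Mukaiyama addition) to give 8, still a silyl enol ether of a β-keto ester. Ionisation of the second acetal lets C2 close the carbocycle in a 6-(enolendo)-exo-trig Mukaiyama-type cyclisation to cyclohexanone 9, and loss of two molecules of methanol with tautomerisation of the resulting dienone gives phenol 10, the aromatisation making the sequence irreversible. The closest known reaction type is the Chan-type formal [3+3] cyclocondensation of 1,3-bis(silyloxy)buta-1,3-dienes with 1,3-dielectrophiles, which with 1,1,3,3-tetramethoxypropane gives 4,5,6-unsubstituted salicylates and with 4-alkoxy dienes 3-alkoxysalicylates. No stereocentre is kept, so the configurations of 8 and 9 are without consequence. The step needs terminal-carbon attack before central-carbon attack and ring closure in preference to chain growth: the first follows from the larger HOMO coefficient at the diene terminus and, 7 being symmetrical, either order would give the same 1,2,3-pattern, while the intramolecular second addition is favoured by dilution and low temperature. A catalytic amount of the silyl triflate should leave the benzyl ether and the primary ester untouched.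

Step 5
Reactants: 10 octadecyl 3-(benzyloxy)-2-hydroxybenzoate
Product: 11 gentiside E (octadecyl 2,3-dihydroxybenzoate)
Conditions: H2 (1 atm), 10% Pd/C, EtOAc/THF, 25 °C; filtration under argon
Reagents that add atoms: none
Why: Heterogeneous hydrogenolysis of the benzylic C–O bond over palladium should free the second phenol and leave the alkyl ester, the arene and the saturated chain untouched.

**Compound list**

1 | ethyl 4-(benzyloxy)-3-oxobutanoate | CCOC(=O)CC(=O)COCc1ccccc1 | starting material
2 | octadecan-1-ol | CCCCCCCCCCCCCCCCCCO | starting material
3 | octadecyl 4-(benzyloxy)-3-oxobutanoate | CCCCCCCCCCCCCCCCCCOC(=O)CC(=O)COCc1ccccc1 | intermediate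
4 | octadecyl 4-(benzyloxy)-3-(trimethylsilyloxy)but-2-enoate | CCCCCCCCCCCCCCCCCCOC(=O)C=C(O[Si](C)(C)C)COCc1ccccc1 | intermediate
5 | lithium dienolate of 4 (lithium 4-(benzyloxy)-1-(octadecyloxy)-3-(trimethylsilyloxy)buta-1,3-dien-1-olate) | CCCCCCCCCCCCCCCCCCOC(O[Li])=CC(O[Si](C)(C)C)=COCc1ccccc1 | intermediate
6 | 4-(benzyloxy)-1-(octadecyloxy)-1,3-bis(trimethylsilyloxy)buta-1,3-diene | CCCCCCCCCCCCCCCCCCOC(O[Si](C)(C)C)=CC(O[Si](C)(C)C)=COCc1ccccc1 | intermediate
7 | 1,1,3,3-tetramethoxypropane | COC(OC)CC(OC)OC | starting material
8 | octadecyl 4-(benzyloxy)-5,7,7-trimethoxy-3-(trimethylsilyloxy)hept-2-enoate | CCCCCCCCCCCCCCCCCCOC(=O)C=C(O[Si](C)(C)C)C(OCc1ccccc1)C(OC)CC(OC)OC | intermediate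
9 | octadecyl 3-(benzyloxy)-4,6-dimethoxy-2-oxocyclohexane-1-carboxylate | CCCCCCCCCCCCCCCCCCOC(=O)C1C(OC)CC(OC)C(OCc2ccccc2)C1=O | intermediate
10 | octadecyl 3-(benzyloxy)-2-hydroxybenzoate | CCCCCCCCCCCCCCCCCCOC(=O)c1cccc(OCc2ccccc2)c1O | intermediate
11 | gentiside E (octadecyl 2,3-dihydroxybenzoate) | CCCCCCCCCCCCCCCCCCOC(=O)c1cccc(O)c1O | target

Total step count: 5. Longest linear sequence: 5.

**Steps most likely to fail**

1. Step 4. The diene could be protodesilylated before it reacts, the sequence could stop after the first addition, or the bis-electrophile could grow chains instead of closing the ring. The fallback would set out from 3 and come back at 10 by a Robinson-type annulation followed by dehydrogenation. Conjugate addition of 3 to acrolein (cat. NEt3, CH2Cl2, 0 °C) would give octadecyl 2-[(benzyloxy)acetyl]-5-oxopentanoate F1. Intramolecular aldol condensation of the benzyloxy-bearing α-carbon onto the aldehyde (TsOH, toluene, water separator) would give octadecyl 3-(benzyloxy)-2-oxocyclohex-3-ene-1-carboxylate F2. Dehydrogenation with DDQ (dioxane, 80 °C) and tautomerisation would then give 10.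

2. Step 3. γ-Deprotonation could remain incomplete if the C18 ester separates from cold THF, silylation could occur on carbon, and the diene could hydrolyse on handling. The fallback would set out from 3 and come back at 10 without silicon. The dianion of 3 (NaH, then n-BuLi, THF, 0 → −78 °C) would add through its γ-carbon to 3,3-dimethoxypropanal to give octadecyl 4-(benzyloxy)-5-hydroxy-7,7-dimethoxy-3-oxoheptanoate F3. Warming F3 with TsOH in wet toluene should unmask the aldehyde, close the ring by intramolecular Knoevenagel condensation and dehydrate twice to 10.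

3. Step 1. Ester exchange could stall, or the β-keto ester could self-condense on prolonged heating, leaving waxy alcohol that is hard to remove. The fallback would set out from 2 and come back at 3 through an acylketene. Meldrum's acid would be acylated with benzyloxyacetyl chloride (pyridine, CH2Cl2, 0 °C) to 5-[2-(benzyloxy)-1-hydroxyethylidene]-2,2-dimethyl-1,3-dioxane-4,6-dione F4. Heating F4 with 2 in toluene would expel acetone and carbon dioxide and trap the acylketene as 3.

**Further compounds**

F1 | step 4 | octadecyl 2-[(benzyloxy)acetyl]-5-oxopentanoate | CCCCCCCCCCCCCCCCCCOC(=O)C(CCC=O)C(=O)COCc1ccccc1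
F2 | step 4 | octadecyl 3-(benzyloxy)-2-oxocyclohex-3-ene-1-carboxylate | CCCCCCCCCCCCCCCCCCOC(=O)C1CCC=C(OCc2ccccc2)C1=O
F3 | step 3 | octadecyl 4-(benzyloxy)-5-hydroxy-7,7-dimethoxy-3-oxoheptanoate | CCCCCCCCCCCCCCCCCCOC(=O)CC(=O)C(OCc1ccccc1)C(O)CC(OC)OC
F4 | step 1 | 5-[2-(benzyloxy)-1-hydroxyethylidene]-2,2-dimethyl-1,3-dioxane-4,6-dione | CC1(C)OC(=O)C(=C(O)COCc2ccccc2)C(=O)O1
A1 | direct plan | 2,3-dihydroxybenzoic acid | O=C(O)c1cccc(O)c1O
A2 | direct plan | octadecan-1-ol | CCCCCCCCCCCCCCCCCCO
A3 | direct plan | 2,3-bis(benzyloxy)benzoic acid | O=C(O)c1cccc(OCc2ccccc2)c1OCc1ccccc1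
A4 | direct plan | octadecyl 2,3-bis(benzyloxy)benzoate | CCCCCCCCCCCCCCCCCCOC(=O)c1cccc(OCc2ccccc2)c1OCc1ccccc1
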